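**Numbering.** Atom labels C1–C10 are daucane labels and are used in all text: C1 quaternary fusion carbon with the angular methyl, C2 and C3 methylenes, C4 the carbinol bearing isopropyl, C5 the fusion methine, C6 CH–O-aroyl, C7 CH2, C8 the methyl-bearing alkene carbon, C9 alkene CH, C10 CH–O-tigloyl. Compound numbers are those of the steps. TBS = tert-butyldimethylsilyl, TES = triethylsilyl, TMS = trimethylsilyl.

## Analysis of the target

Target 27 is a daucane diester: a cyclopentane (C1–C5) fused through C1–C5 to a cycloheptene (C1, C5–C10) with the double bond at C8=C9. The five stereocentres C10, C1, C5, C4 and C6 are contiguous and read 1R,4R,5S,6S,10S. The angular methyl, H5, the isopropyl group and the C6 oxygen lie on one face; the C4 hydroxyl and the C10 oxygen lie on the other, so the ring fusion is cis. Sensitive points are the allylic tiglate at C10, the free tertiary alcohol at C4, the free phenol, and the need to place two different acyl groups on two secondary hydroxyls. The hard parts are the quaternary C1 wedged between the C10 carbinol and the fusion, the fully substituted C4 next to C5, and the cis fusion of a five- to a seven-membered ring. The route rests on one feature: C1 is quaternary, is bonded to C2, and sits next to C10, a carbon that can be a ketone. That is the retron of a pinacol shift (C5 moving from C10 to C1) which ends a Prins closure of the C2–C3 bond.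

## Retrosynthetic reasoning

**C6 ester (27 ⇒ 26 ⇒ 25).** The aroyl C–O bond is cut first, through the phenol-protected ester 26 to diol 25. In 25 the only other hydroxyl is the tertiary one at C4, which does not compete in acylation, so no protecting group is needed between them. The phenol is masked as an aryl acetate that an amine removes without touching the two alkyl esters.

**C10 ester (25 ⇒ 24 ⇒ 23).** The tigloyl C–O bond is cut with O6 and O4 as silyl ethers. The two secondary oxygens are told apart by their history, not by reactivity: O6 is silylated early, O10 appears late.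

**C10 carbinol and the alkene (23 ⇒ 22 ⇒ 21).** The carbinol goes back to enone 22 and then to the saturated ketone 21. Because C1 is quaternary, 21 can be desaturated only toward C9–C8, which is where the target has its alkene. C8 may therefore be a stereocentre in all earlier intermediates and is used as the source of absolute configuration. The forward reduction must deliver hydride to the face of the angular methyl.

**C3 (21 ⇒ 20).** The C3 methylene is traced to the methylthio group of 20, the residue of the cation initiator.

**Key disconnection (20 ⇒ 19 ⇒ 18 ⇒ 17).** C1–C5 and C2–C3 are cut. Moving C5 back from C1 to C10 turns the cycloheptanone into a cyclohexane and the cyclopentane into a six-membered ring holding the tertiary cation 19. Cutting C2–C3 opens that ring to thionium ion 18 and so to dithioacetal 17. These bonds are chosen because one cut removes both rings and the quaternary centre and leaves a monocyclic cyclohexane, where the other centres can be set by ring-based control. The forward step must ionise only the dithioacetal, close C2–C3 through a chair, and move C5 (not C9) with retention.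

**C4–isopropyl bond (17 ⇒ 16 ⇒ 15).** Behind the silyl ether lies tertiary alcohol 16, cut at the C4–isopropyl bond to ketone 15. Isopropyl is the group cut because the other pairing (isopropyl ketone plus dithioacetal anion) would give the C4 epimer under the same facial preference. A direct aldol onto a hindered dialkyl ketone to make C4–C5 would be reversible and would offer no control at C4. The forward addition must come from the carbonyl face turned away from the quaternary C10.

**C10–propenyl bond and C4 oxidation level (15 ⇒ 14 ⇒ 13 ⇒ 12).** The propenyl group has to be in place before the C4 ketone exists, since a 1,3-diketone spanning C4 and C10 would be enolised and could not be addressed selectively. C4 is therefore a carbinol during the addition and is oxidised afterwards. The C10 configuration is lost in the key step; it only needs to put the alkene trans to the side chain.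

**C5–C4 and C6–O (12 ⇒ 11 ⇒ 5 + 8).** Ketone 12 is cut at C5–C4 (aldol) and at C6–O (from a C–B bond), giving enone 5, aldehyde 8 and a boryl nucleophile. Conjugate addition creates the enolate regiospecifically at C5, which deprotonation of a 3-silyloxy ketone could not do. The C8 methyl of 5 sends boron to the opposite face, and boron sends the aldehyde trans to itself.

**Building blocks (8 ⇒ 7 ⇒ 6; 5 ⇒ 4 ⇒ 3 ⇒ 2 ⇒ 1).** Aldehyde 8 comes from formylation of 6 through lithio compound 7. Enone 5 is (S)-pulegone 1 without its isopropylidene group: epoxide 2, thiolate-induced retro-aldol to 3, and elimination of sulfoxide 4.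

## Alternatives that were turned down

**Alternative 1:** The disconnection cuts C9–C10 and C6–C7, taking out C7–C8–C9 as the bis-allyl donor A3 and leaving the cis-1,2-diformylcyclopentane A2. In the forward step indium would allylate both aldehydes of A2 in turn and close the seven-membered ring as the 8-methylene-6,10-diol A1.
- For: it is convergent, brings both ring oxygens and the C8 carbon in one operation, tolerates water, and needs no sulfur removal, dehydrogenation or ketone reduction afterwards. On step count after ring closure it is stronger than the chosen route.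
- Against: two carbinol centres (C6, C10) form with weak control, the second during an entropically poor seven-membered closure that competes with oligomerisation. C5 of A2 is α to an aldehyde and can epimerise to the trans dialdehyde. A1 has two secondary hydroxyls of similar reactivity that must receive different acyl groups. The exocyclic alkene can isomerise to C7=C8 as easily as to C8=C9. A2 itself still needs C1, C4 and C5 set.
- In exchange the chosen route offers C5 and C6 fixed on a cyclohexane template, C1 set by a stereospecific shift, and O6/O10 differentiated automatically.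

**Alternative 2:** The cyclopentane is made by contracting the ring of (S)-terpinen-4-ol A6. A Lewis acid opens epoxy ketone A5 at the methyl-bearing carbon, and the acyl carbon C5 shifts from C10 to C1 to give the 2-formylcyclopentanone A4.
- For: C4 with its isopropyl group and oxygen comes from the chiral pool, and C1 is set by an invertive acyl shift. This is stronger than the chosen route at C4, which there needs an organometallic addition to a crowded ketone.
- Against: only the small ring is built. The cycloheptene, with C5, C6 and C10 still to be set, must be annulated onto a 1,3-dicarbonyl whose quaternary α-carbon invites deformylation. C5 is a ketone and must later become a methine of defined configuration. A5 needs a regioselective allylic oxidation and a face-selective epoxidation, and natural A6 is of modest enantiopurity.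
- In exchange the chosen route forms both rings and C1 in one step, with C5 and C6 already in place.

**Alternative 3:** The disconnection cuts C5–C6 and O–C4. An intramolecular cycloaddition of nitrile oxide A8 onto the C4=C5 bond of its cyclopentene would close the carbocycle and the isoxazoline A7.
- For: the suprafacial addition sets the C4 oxygen and C6 cis on the cyclopentene, and delivery from the C1 tether fixes both relative to C1. The C8=C9 alkene is already present, and N–O cleavage unmasks the C4 hydroxyl. On C4 and on the alkene this is as strong as or stronger than the chosen route.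
- Against: a seven-membered ring must form by attack on a trisubstituted alkene next to a quaternary carbon, in competition with nitrile oxide dimerisation. A8 requires separate asymmetric construction of C1 and C10 and a Z-trisubstituted alkene. The N–O bond must be cleaved reductively beside an alkene, and the C6 ketone then reduced selectively.
- In exchange the chosen route offers a precursor from one cheap chiral building block, with all control relayed from a single methyl stereocentre, and a ring-forming step with close analogy for this ring system.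

Key step: step 12

Remark on the chemistry: the descriptors of the target place H5 and the C1 methyl on the same face, so the cis-fused daucane is addressed. C3 of 19 and 20 and the side-chain carbinol of 10–13 are transient centres, drawn as the expected epimer or left open.

## Route

Step 1
Reactants: 1 (S)-pulegone
Product: 2 (6S)-2,2,6-trimethyl-1-oxaspiro[2.5]octan-4-one (pulegone oxide; both spiro epimers)
Conditions: 30% H2O2, LiOH (cat.), MeOH, 0 → 23 °C
Reagents that add atoms: hydrogen peroxide, OO
Why: Weitz–Scheffer nucleophilic epoxidation of the electron-poor tetrasubstituted enone; the epoxide configuration is of no consequence because both of its carbons lose their stereochemistry in steps 2 and 3.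

Step 2
Reactants: 2 pulegone oxide
Product: 3 (5S)-5-methyl-2-(phenylsulfanyl)cyclohexan-1-one (both C2 epimers)
Conditions: PhSH, NaH, THF, 66 °C; aq. NH4Cl
Reagents that add atoms: thiophenol, Sc1ccccc1
Why: The thiolate opens the α,β-epoxy ketone at the α-carbon and the β-alkoxide expels acetone by retro-aldol cleavage; the methyl stereocentre is not touched.

Step 3
Reactants: 3 (5S)-5-methyl-2-(phenylsulfanyl)cyclohexan-1-one
Product: 5 (5S)-5-methylcyclohex-2-en-1-one, via sulfoxide 4 (not isolated)
Conditions: mCPBA, CH2Cl2, −78 °C; then CaCO3, toluene, 110 °C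
Reagents that add atoms: none
Why: Sulfide oxidation followed by thermal syn-elimination of the sulfoxide; only one neighbouring carbon carries hydrogens, so the conjugated enone forms regiospecifically.

Step 4
Reactants: 6 bis(methylsulfanyl)methane
Product: 8 2,2-bis(methylsulfanyl)acetaldehyde, via lithiated dithioacetal 7 (not isolated)
Conditions: n-BuLi, THF, −78 → −20 °C; DMF, −78 °C; aq. NH4Cl
Reagents that add atoms: N,N-dimethylformamide, CN(C)C=O
Why: Deprotonation of the C–H acidified by two sulfur atoms and formylation of the carbanion; the tetrahedral adduct persists until work-up, so the aldehyde is not attacked twice.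

Step 5
Reactants: 5 (5S)-5-methylcyclohex-2-en-1-one; 8 2,2-bis(methylsulfanyl)acetaldehyde
Product: 11 (2S,3S,5S)-3-hydroxy-2-[1-hydroxy-2,2-bis(methylsulfanyl)ethyl]-5-methylcyclohexan-1-one, via boron enolate 9 (not isolated), via boryl aldolate 10 (not isolated)
Conditions: CuCl (5 mol %), 1,2-bis(diphenylphosphino)benzene (5 mol %), NaOtBu (10 mol %), B2pin2, THF, 0 → 23 °C; then 8, −78 → −20 °C; then NaBO3·4H2O, THF–H2O, 0 °C
Reagents that add atoms: sodium perborate, [Na+].[O-]OB=O
Why: Copper-catalysed conjugate borylation, aldol trapping of the boron enolate and C–B oxidation in one flask. The monovalent copper boryl adds anti to the ring methyl and the aldehyde adds anti to the new C–B bond through a closed Zimmerman–Traxler arrangement, which sets C6 and C5 from the one existing centre. The side-chain carbinol centre is removed in step 8, and dithioacetals tolerate buffered perborate, which attacks boron as a nucleophile.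

Step 6
Reactants: 11 keto diol
Product: 12 (2R,3S,5S)-3-[(tert-butyldimethylsilyl)oxy]-2-[1-hydroxy-2,2-bis(methylsulfanyl)ethyl]-5-methylcyclohexan-1-one
Conditions: TBSCl (1.05 equiv), imidazole, DMF, −20 → 0 °C
Reagents that add atoms: tert-butyldimethylsilyl chloride, CC(C)(C)[Si](C)(C)Cl
Why: Chemoselective silylation: the ring hydroxyl is flanked by a methylene, whereas the side-chain hydroxyl lies between the ring methine and the bis(methylsulfanyl)methyl group, so one equivalent of the bulky chloride should take the former.

Step 7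
Reactants: 12 silyloxy hydroxy ketone
Product: 13 (1S,2R,3S,5S)-3-[(tert-butyldimethylsilyl)oxy]-2-[1-hydroxy-2,2-bis(methylsulfanyl)ethyl]-5-methyl-1-(prop-1-en-2-yl)cyclohexan-1-ol
Conditions: isopropenylmagnesium bromide (3 equiv), CeCl3, THF, −78 °C; aq. NH4Cl
Reagents that add atoms: isopropenylmagnesium bromide, C=C(C)[Mg]Br
Why: Organocerium 1,2-addition to an enolisable β-hydroxy ketone; one equivalent is spent on the hydroxyl and the weakly basic cerium alkoxide should not undergo retro-aldol cleavage at −78 °C. The nucleophile enters equatorially, anti to the neighbouring side chain and to the axial ring methyl, which places the alkenyl group trans to the side chain; this centre becomes trigonal again in step 12.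

Step 8
Reactants: 13 diol
Product: 14 1-[(1R,2S,4S,6S)-6-[(tert-butyldimethylsilyl)oxy]-2-hydroxy-4-methyl-2-(prop-1-en-2-yl)cyclohexyl]-2,2-bis(methylsulfanyl)ethan-1-one
Conditions: Dess–Martin periodinane, NaHCO3, CH2Cl2, 0 → 23 °C
Reagents that add atoms: none
Why: Dess–Martin oxidation of the secondary alcohol under buffered conditions; the tertiary allylic alcohol and the thioether sulfur atoms are not oxidised.

Step 9
Reactants: 14 hydroxy ketone
Product: 15 1-[(1R,2S,4S,6S)-6-[(tert-butyldimethylsilyl)oxy]-4-methyl-2-(prop-1-en-2-yl)-2-[(trimethylsilyl)oxy]cyclohexyl]-2,2-bis(methylsulfanyl)ethan-1-one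
Conditions: N-(trimethylsilyl)imidazole, CH2Cl2, 23 °C
Reagents that add atoms: N-(trimethylsilyl)imidazole, C[Si](C)(C)n1ccnc1
Why: Silyl transfer to the tertiary alcohol without added base, so the acidic α-keto dithioacetal C–H is not enolised; the ether prevents a β-alkoxide, and with it retro-aldol cleavage of the C5–C10 bond, in step 10.

Step 10
Reactants: 15 keto dithioacetal
Product: 16 (2R)-2-[(1S,2S,4S,6S)-6-[(tert-butyldimethylsilyl)oxy]-4-methyl-2-(prop-1-en-2-yl)-2-[(trimethylsilyl)oxy]cyclohexyl]-3-methyl-1,1-bis(methylsulfanyl)butan-2-ol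
Conditions: i-PrMgCl, CeCl3, THF, −78 → −40 °C; aq. NH4Cl
Reagents that add atoms: isopropylmagnesium chloride, CC(C)[Mg]Cl
Why: Organocerium addition to a hindered, readily enolised ketone, the case for which cerium reagents are the standard answer. Felkin–Anh control sets C4: the carbonyl oxygen points away from H5, the bis(methylsulfanyl)methyl group eclipses the C5–H bond, and isopropyl enters anti to the quaternary C10, from the face flanked by C6, which gives the 4R alcohol.

Step 11
Reactants: 16 tertiary alcohol
Product: 17 triethyl{[(2R)-2-[(1R,2S,4S,6S)-6-[(tert-butyldimethylsilyl)oxy]-4-methyl-2-(prop-1-en-2-yl)-2-[(trimethylsilyl)oxy]cyclohexyl]-3-methyl-1,1-bis(methylsulfanyl)butan-2-yl]oxy}silane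
Conditions: TESOTf, 2,6-lutidine, CH2Cl2, −78 → 0 °C
Reagents that add atoms: triethylsilyl trifluoromethanesulfonate, CC[Si](CC)(CC)OS(=O)(=O)C(F)(F)F
Why: A silyl triflate with a hindered pyridine base silylates the congested tertiary alcohol; the tertiary TMS ether, the dithioacetal and the alkene are inert to these conditions.

Step 12
Reactants: 17 dithioacetal
Product: 20 (1R,3S,4R,5S,6S,8S)-6-[(tert-butyldimethylsilyl)oxy]-3-(methylsulfanyl)-4-[(triethylsilyl)oxy]daucan-10-one (cis-fused), via thionium ion 18 (not isolated), via tertiary cation 19 (not isolated)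
Conditions: Me2S(SMe)BF4, 2,6-di-tert-butyl-4-methylpyridine, CH2Cl2, −45 → 0 °C
Reagents that add atoms: none
Why: The thiophilic sulfonium salt methylthiolates one sulfur of the dithioacetal, which leaves as dimethyl disulfide and gives thionium ion 18; the 2-propenyl group attacks through its terminal carbon (C2–C3 bond) to give tertiary cation 19, and ring carbon C5 then shifts from C10 to C1 as the silyl ether collapses to the C10 ketone. This is the thionium-initiated Prins–pinacol ring-enlarging cyclopentane annulation of 1-alkenyl-2-(acetal-tethered)cycloalkanol silyl ethers. The Prins event is a six-membered closure, endo with respect to the alkene, through a chair in which the new ring is trans-fused to the cyclohexane (propenyl and side chain both equatorial); the pinacol shift contracts this ring to the cyclopentane and enlarges the cyclohexane to the cycloheptanone. C1 is set by the suprafacial shift: C5 migrates with retention to the face of the cation on which it already lies, so the angular methyl ends cis to H5. C3 is set by the chair (methylthio pseudo-equatorial, on the side of the C4 silyloxy group) and is removed in step 13; C4, C5, C6 and C8 are untouched. The step needs the sulfonium salt to ionise only the dithioacetal, which the silyl ethers allow because they are not thiophilic. It needs the C10–C5 bond and not C10–C9 to migrate: C9 is equatorial on the cationic ring and lies near the nodal plane of the empty orbital, and C5 is the more substituted carbon. It needs the Prins closure to outrun a 1,2-shift of a C4 substituent to C3, which the weakly donating silyloxy group and the stabilised thionium centre disfavour.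

Step 13
Reactants: 20 methylthio ketone
Product: 21 (1R,4R,5S,6S,8S)-6-[(tert-butyldimethylsilyl)oxy]-4-[(triethylsilyl)oxy]daucan-10-one
Conditions: Raney Ni (deactivated in refluxing acetone), EtOH, 23 °C
Reagents that add atoms: none
Why: Raney nickel hydrogenolysis of the C–S bond; with deactivated nickel at ambient temperature the ketone next to the quaternary carbon should survive.

Step 14
Reactants: 21 saturated ketone
Product: 22 (1R,4R,5S,6S)-6-[(tert-butyldimethylsilyl)oxy]-4-[(triethylsilyl)oxy]dauc-8-en-10-one
Conditions: IBX, DMSO–fluorobenzene, 70 °C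
Reagents that add atoms: none
Why: Dehydrogenation of a ketone to the enone by the pentavalent iodine reagent IBX through the enol; C1 is quaternary, so only C9–C8 can be desaturated, and the C8 stereocentre that served as relay is erased.

Step 15
Reactants: 22 enone
Product: 23 (1R,4R,5S,6S,10S)-6-[(tert-butyldimethylsilyl)oxy]-4-[(triethylsilyl)oxy]dauc-8-en-10-ol
Conditions: NaBH4, CeCl3·7H2O, MeOH, −78 °C
Reagents that add atoms: none
Why: Luche 1,2-reduction of the enone. In the favoured half-chair the bulky C4 and the C6 silyloxy group are equatorial on the seven-membered ring, the C1–C2 bond is pseudo-axial and the angular methyl lies near the carbonyl plane, so hydride should enter anti to C2, on the convex face of the cis-fused bicycle, and give the 10S alcohol with oxygen trans to the methyl.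

Step 16
Reactants: 23 allylic alcohol
Product: 24 (1R,4R,5S,6S,10S)-6-[(tert-butyldimethylsilyl)oxy]-4-[(triethylsilyl)oxy]dauc-8-en-10-yl (E)-2-methylbut-2-enoate
Conditions: tiglic acid, 2,4,6-trichlorobenzoyl chloride, Et3N, THF; then 23, DMAP, toluene, 23 → 40 °C
Reagents that add atoms: tiglic acid, C/C=C(\C)C(=O)O
Why: Yamaguchi esterification through the mixed anhydride acylates the hindered allylic alcohol under DMAP catalysis with retention at C10; it avoids an acid chloride–amine pairing that could deconjugate the tigloyl unit through a vinylketene.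

Step 17
Reactants: 24 bis-silyl ether
Product: 25 (1R,4R,5S,6S,10S)-4,6-dihydroxydauc-8-en-10-yl (E)-2-methylbut-2-enoate
Conditions: HF·pyridine, pyridine, THF, 0 → 23 °C
Reagents that add atoms: none
Why: Fluoride cleavage of both silyl ethers under buffered, weakly acidic conditions that leave the allylic ester in place; the C6 and C10 oxygens are on opposite faces of the ring, so acyl migration is not expected.

Step 18
Reactants: 25 diol
Product: 26 (1R,4R,5S,6S,10S)-4-hydroxy-10-{[(E)-2-methylbut-2-enoyl]oxy}dauc-8-en-6-yl 4-acetoxybenzoate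
Conditions: 4-acetoxybenzoyl chloride, DMAP, Et3N, CH2Cl2, 23 °C
Reagents that add atoms: 4-acetoxybenzoyl chloride, CC(=O)Oc1ccc(cc1)C(Cl)=O
Why: DMAP-catalysed acylation is selective for the secondary C6 hydroxyl; the tertiary C4 hydroxyl is not acylated under these conditions.

Step 19
Reactants: 26 aryl acetate
Product: 27 (1R,4R,5S,6S,10S)-4-hydroxy-10-{[(E)-2-methylbut-2-enoyl]oxy}dauc-8-en-6-yl 4-hydroxybenzoate (CNP0273650.3)
Conditions: pyrrolidine, CH2Cl2, 0 °C
Reagents that add atoms: none
Why: Aminolysis of the aryl acetate, which is far more electrophilic than the two alkyl esters; the tiglate is a poor Michael acceptor because of its α- and β-methyl groups.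

## Compound list

1 | (S)-pulegone, (5S)-5-methyl-2-(propan-2-ylidene)cyclohexan-1-one | C[C@H]1CCC(=C(C)C)C(=O)C1 | starting material
2 | (6S)-2,2,6-trimethyl-1-oxaspiro[2.5]octan-4-one (both spiro epimers) | C[C@H]1CCC2(OC2(C)C)C(=O)C1 | intermediate
3 | (5S)-5-methyl-2-(phenylsulfanyl)cyclohexan-1-one (both C2 epimers) | C[C@H]1CCC(Sc2ccccc2)C(=O)C1 | intermediate
4 | (5S)-5-methyl-2-(phenylsulfinyl)cyclohexan-1-one (formed in the flask) | C[C@H]1CCC(S(=O)c2ccccc2)C(=O)C1 | intermediate
5 | (5S)-5-methylcyclohex-2-en-1-one | C[C@H]1CC=CC(=O)C1 | intermediate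
6 | bis(methylsulfanyl)methane | CSCSC | starting material
7 | [bis(methylsulfanyl)methyl]lithium (formed in the flask) | [Li]C(SC)SC | intermediate
8 | 2,2-bis(methylsulfanyl)acetaldehyde | O=CC(SC)SC | intermediate
9 | pinacolboron enolate of 5-methyl-3-(pinacolboryl)cyclohexanone, boryl trans to methyl (formed in the flask) | CC1(C)OB(OC2=C[C@@H](B3OC(C)(C)C(C)(C)O3)C[C@H](C)C2)OC1(C)C | intermediate
10 | O-pinacolboryl aldolate of 9 and 8, 2,3-trans and 3,5-trans (formed in the flask) | O=C1C[C@@H](C)C[C@H](B2OC(C)(C)C(C)(C)O2)[C@H]1C(OB3OC(C)(C)C(C)(C)O3)C(SC)SC | intermediate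
11 | (2S,3S,5S)-3-hydroxy-2-[1-hydroxy-2,2-bis(methylsulfanyl)ethyl]-5-methylcyclohexan-1-one (side-chain carbinol open) | O=C1C[C@@H](C)C[C@H](O)[C@H]1C(O)C(SC)SC | intermediate
12 | (2R,3S,5S)-3-[(tert-butyldimethylsilyl)oxy]-2-[1-hydroxy-2,2-bis(methylsulfanyl)ethyl]-5-methylcyclohexan-1-one | O=C1C[C@@H](C)C[C@H](O[Si](C)(C)C(C)(C)C)[C@H]1C(O)C(SC)SC | intermediate
13 | (1S,2R,3S,5S)-3-[(tert-butyldimethylsilyl)oxy]-2-[1-hydroxy-2,2-bis(methylsulfanyl)ethyl]-5-methyl-1-(prop-1-en-2-yl)cyclohexan-1-ol | C=C(C)[C@]1(O)C[C@@H](C)C[C@H](O[Si](C)(C)C(C)(C)C)[C@H]1C(O)C(SC)SC | intermediate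
14 | 1-[(1R,2S,4S,6S)-6-[(tert-butyldimethylsilyl)oxy]-2-hydroxy-4-methyl-2-(prop-1-en-2-yl)cyclohexyl]-2,2-bis(methylsulfanyl)ethan-1-one | C=C(C)[C@]1(O)C[C@@H](C)C[C@H](O[Si](C)(C)C(C)(C)C)[C@H]1C(=O)C(SC)SC | intermediate
15 | 1-[(1R,2S,4S,6S)-6-[(tert-butyldimethylsilyl)oxy]-4-methyl-2-(prop-1-en-2-yl)-2-[(trimethylsilyl)oxy]cyclohexyl]-2,2-bis(methylsulfanyl)ethan-1-one | C=C(C)[C@]1(O[Si](C)(C)C)C[C@@H](C)C[C@H](O[Si](C)(C)C(C)(C)C)[C@H]1C(=O)C(SC)SC | intermediate
16 | (2R)-2-[(1S,2S,4S,6S)-6-[(tert-butyldimethylsilyl)oxy]-4-methyl-2-(prop-1-en-2-yl)-2-[(trimethylsilyl)oxy]cyclohexyl]-3-methyl-1,1-bis(methylsulfanyl)butan-2-ol | C=C(C)[C@]1(O[Si](C)(C)C)C[C@@H](C)C[C@H](O[Si](C)(C)C(C)(C)C)[C@H]1[C@](O)(C(C)C)C(SC)SC | intermediate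
17 | triethyl{[(2R)-2-[(1R,2S,4S,6S)-6-[(tert-butyldimethylsilyl)oxy]-4-methyl-2-(prop-1-en-2-yl)-2-[(trimethylsilyl)oxy]cyclohexyl]-3-methyl-1,1-bis(methylsulfanyl)butan-2-yl]oxy}silane | C=C(C)[C@]1(O[Si](C)(C)C)C[C@@H](C)C[C@H](O[Si](C)(C)C(C)(C)C)[C@H]1[C@](O[Si](CC)(CC)CC)(C(C)C)C(SC)SC | intermediate
18 | S-methyl thionium tetrafluoroborate formed from 17 by loss of one methylthio group (formed in the flask) | C=C(C)[C@]1(O[Si](C)(C)C)C[C@@H](C)C[C@H](O[Si](C)(C)C(C)(C)C)[C@H]1[C@](O[Si](CC)(CC)CC)(C(C)C)C=[S+]C.F[B-](F)(F)F | intermediate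
19 | tertiary C1 cation of the trans-fused Prins bicycle, tetrafluoroborate (formed in the flask) | C[C+]1C[C@H](SC)[C@@](O[Si](CC)(CC)CC)(C(C)C)[C@@H]2[C@@H](O[Si](C)(C)C(C)(C)C)C[C@H](C)C[C@@]12O[Si](C)(C)C.F[B-](F)(F)F | intermediate
20 | (1R,3S,4R,5S,6S,8S)-6-[(tert-butyldimethylsilyl)oxy]-3-(methylsulfanyl)-4-[(triethylsilyl)oxy]daucan-10-one | O=C1C[C@@H](C)C[C@H](O[Si](C)(C)C(C)(C)C)[C@@H]2[C@@]1(C)C[C@H](SC)[C@@]2(O[Si](CC)(CC)CC)C(C)C | intermediate
21 | (1R,4R,5S,6S,8S)-6-[(tert-butyldimethylsilyl)oxy]-4-[(triethylsilyl)oxy]daucan-10-one | O=C1C[C@@H](C)C[C@H](O[Si](C)(C)C(C)(C)C)[C@@H]2[C@@]1(C)CC[C@@]2(O[Si](CC)(CC)CC)C(C)C | intermediate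
22 | (1R,4R,5S,6S)-6-[(tert-butyldimethylsilyl)oxy]-4-[(triethylsilyl)oxy]dauc-8-en-10-one | O=C1C=C(C)C[C@H](O[Si](C)(C)C(C)(C)C)[C@@H]2[C@@]1(C)CC[C@@]2(O[Si](CC)(CC)CC)C(C)C | intermediate
23 | (1R,4R,5S,6S,10S)-6-[(tert-butyldimethylsilyl)oxy]-4-[(triethylsilyl)oxy]dauc-8-en-10-ol | O[C@H]1C=C(C)C[C@H](O[Si](C)(C)C(C)(C)C)[C@@H]2[C@@]1(C)CC[C@@]2(O[Si](CC)(CC)CC)C(C)C | intermediate
24 | (1R,4R,5S,6S,10S)-6-[(tert-butyldimethylsilyl)oxy]-4-[(triethylsilyl)oxy]dauc-8-en-10-yl (E)-2-methylbut-2-enoate | C/C=C(\C)C(=O)O[C@H]1C=C(C)C[C@H](O[Si](C)(C)C(C)(C)C)[C@@H]2[C@@]1(C)CC[C@@]2(O[Si](CC)(CC)CC)C(C)C | intermediate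
25 | (1R,4R,5S,6S,10S)-4,6-dihydroxydauc-8-en-10-yl (E)-2-methylbut-2-enoate | C/C=C(\C)C(=O)O[C@H]1C=C(C)C[C@H](O)[C@@H]2[C@@]1(C)CC[C@@]2(O)C(C)C | intermediate
26 | (1R,4R,5S,6S,10S)-4-hydroxy-10-{[(E)-2-methylbut-2-enoyl]oxy}dauc-8-en-6-yl 4-acetoxybenzoate | C/C=C(\C)C(=O)O[C@H]1C=C(C)C[C@H](OC(=O)c2ccc(OC(C)=O)cc2)[C@@H]2[C@@]1(C)CC[C@@]2(O)C(C)C | intermediate
27 | (1R,4R,5S,6S,10S)-4-hydroxy-10-{[(E)-2-methylbut-2-enoyl]oxy}dauc-8-en-6-yl 4-hydroxybenzoate | C/C=C(\C)C(=O)O[C@H]1C=C(C)C[C@H](OC(=O)c2ccc(O)cc2)[C@@H]2[C@@]1(C)CC[C@@]2(O)C(C)C | target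

## Step count and weak points

Total step count: 19. Longest linear sequence: 18 steps (1 to 27 through steps 1–3 and 5–19); step 4 is a one-step side branch.

**Step 12 (key step).** The most likely failure is a 1,2-shift inside the side chain (isopropyl or C5 moving from C4 to the thionium carbon, with loss of the C4 silyl group) overtaking the Prins closure. The closure needs a crowded rotamer in which the silyl ethers on C4 and C10 are 1,3-syn on the forming ring, so it may be slow. The fallback makes that rotamer the only one available by tying O4 to O10. From 16, the tertiary TMS ether is cleaved (K2CO3, MeOH) to the diol, (2R)-2-[(1R,2S,4S,6S)-6-[(tert-butyldimethylsilyl)oxy]-2-hydroxy-4-methyl-2-(prop-1-en-2-yl)cyclohexyl]-3-methyl-1,1-bis(methylsulfanyl)butan-2-ol F1. This is closed with i-Pr2Si(OTf)2 and 2,6-lutidine to the six-membered cyclic diisopropylsilylene of the two tertiary oxygens F2, which holds the dithioacetal carbon beside the propenyl group. Treatment with Me2S(SMe)BF4 as in step 12, followed by a K2CO3–MeOH work-up that cleaves the residual fluorosilyl ether on O4, should give the C4-hydroxy analogue of 20, (1R,3S,4R,5S,6S,8S)-6-[(tert-butyldimethylsilyl)oxy]-4-hydroxy-3-(methylsulfanyl)daucan-10-one F3. Raney Ni then gives the C4-hydroxy analogue of 21, F4, and TESOTf with 2,6-lutidine returns to the route at 21.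

**Step 10.** The most likely failure is delivery of the isopropyl group to the wrong face. The ketone is flanked by a methine that itself adjoins a quaternary carbon, and the Felkin–Anh preference is untested in so crowded a setting. Loss of reagent to deprotonation of the acidic C3–H would only return 15. The fallback exchanges the roles of the two C4 substituents, which turns a given facial bias into the opposite C4 configuration and removes the acidic C–H. From 5, the coupling of step 5 is run with 2-methylpropanal to give the keto diol (3-hydroxy-2-(1-hydroxy-2-methylpropyl)-5-methylcyclohexan-1-one, 2,3-trans and 3,5-trans) F5. Silylation as in step 6 gives its C3 TBS ether F6, 2-propenylcerium addition as in step 7 gives the diol F7, and Dess–Martin oxidation gives the isopropyl ketone F8. N-(trimethylsilyl)imidazole gives its tertiary TMS ether F9. Addition of the lithiated dithioacetal 7 (THF, −78 °C) to F9 from the face that the isopropyl reagent had taken in step 10 then gives 16.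

**Step 6.** The most likely failure is poor site selectivity (silylation of the side-chain hydroxyl or of both), since both hydroxyls are secondary. The fallback never lets the two hydroxyls coexist. From 5 and 8, the coupling of step 5 is stopped before the oxidation (aq. NH4Cl) to give the boryl aldol, 2-[1-hydroxy-2,2-bis(methylsulfanyl)ethyl]-5-methyl-3-(pinacolboryl)cyclohexan-1-one F10. Its only hydroxyl is silylated (TESCl, imidazole) to F11, and the C–B bond is then oxidised (NaBO3·4H2O) to the ring alcohol F12. TBSCl with imidazole gives the bis-silyl ketone F13, and 2-propenylcerium addition gives the tertiary alcohol F14, which also takes the free hydroxyl out of that step. PPTS in MeOH cleaves the secondary TES ether selectively and returns to the route at 13.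

**Step 15.** The most likely failure is poor facial selectivity: hydride could arrive from the cyclopentane face if the cycloheptenone adopts the conformer with the angular methyl pseudo-axial. The fallback uses the epimeric alcohol, (1R,4R,5S,6S,10R)-6-[(tert-butyldimethylsilyl)oxy]-4-[(triethylsilyl)oxy]dauc-8-en-10-ol F15. Mitsunobu esterification of F15 with tiglic acid (PPh3, diisopropyl azodicarboxylate, toluene, 0 → 23 °C) installs the ester with inversion and comes back to the route at 24.

## Further compounds

F1 | step 12 | (2R)-2-[(1R,2S,4S,6S)-6-[(tert-butyldimethylsilyl)oxy]-2-hydroxy-4-methyl-2-(prop-1-en-2-yl)cyclohexyl]-3-methyl-1,1-bis(methylsulfanyl)butan-2-ol | C=C(C)[C@]1(O)C[C@@H](C)C[C@H](O[Si](C)(C)C(C)(C)C)[C@H]1[C@](O)(C(C)C)C(SC)SC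
F2 | step 12 | cyclic diisopropylsilylene of F1 bridging the two tertiary oxygens | C=C(C)[C@]12C[C@@H](C)C[C@H](O[Si](C)(C)C(C)(C)C)[C@H]1[C@](C(C)C)(C(SC)SC)O[Si](C(C)C)(C(C)C)O2
F3 | step 12 | (1R,3S,4R,5S,6S,8S)-6-[(tert-butyldimethylsilyl)oxy]-4-hydroxy-3-(methylsulfanyl)daucan-10-one | O=C1C[C@@H](C)C[C@H](O[Si](C)(C)C(C)(C)C)[C@@H]2[C@@]1(C)C[C@H](SC)[C@@]2(O)C(C)C
F4 | step 12 | (1R,4R,5S,6S,8S)-6-[(tert-butyldimethylsilyl)oxy]-4-hydroxydaucan-10-one | O=C1C[C@@H](C)C[C@H](O[Si](C)(C)C(C)(C)C)[C@@H]2[C@@]1(C)CC[C@@]2(O)C(C)C
F5 | step 10 | 3-hydroxy-2-(1-hydroxy-2-methylpropyl)-5-methylcyclohexan-1-one (2,3-trans; 3,5-trans; 5S) | O=C1C[C@@H](C)C[C@H](O)[C@H]1C(O)C(C)C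
F6 | step 10 | 3-[(tert-butyldimethylsilyl)oxy]-2-(1-hydroxy-2-methylpropyl)-5-methylcyclohexan-1-one | O=C1C[C@@H](C)C[C@H](O[Si](C)(C)C(C)(C)C)[C@H]1C(O)C(C)C
F7 | step 10 | 3-[(tert-butyldimethylsilyl)oxy]-2-(1-hydroxy-2-methylpropyl)-5-methyl-1-(prop-1-en-2-yl)cyclohexan-1-ol | C=C(C)[C@]1(O)C[C@@H](C)C[C@H](O[Si](C)(C)C(C)(C)C)[C@H]1C(O)C(C)C
F8 | step 10 | 1-{6-[(tert-butyldimethylsilyl)oxy]-2-hydroxy-4-methyl-2-(prop-1-en-2-yl)cyclohexyl}-2-methylpropan-1-one | C=C(C)[C@]1(O)C[C@@H](C)C[C@H](O[Si](C)(C)C(C)(C)C)[C@H]1C(=O)C(C)C
F9 | step 10 | 1-{6-[(tert-butyldimethylsilyl)oxy]-4-methyl-2-(prop-1-en-2-yl)-2-[(trimethylsilyl)oxy]cyclohexyl}-2-methylpropan-1-one | C=C(C)[C@]1(O[Si](C)(C)C)C[C@@H](C)C[C@H](O[Si](C)(C)C(C)(C)C)[C@H]1C(=O)C(C)C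
F10 | step 6 | 2-[1-hydroxy-2,2-bis(methylsulfanyl)ethyl]-5-methyl-3-(4,4,5,5-tetramethyl-1,3,2-dioxaborolan-2-yl)cyclohexan-1-one | O=C1C[C@@H](C)C[C@H](B2OC(C)(C)C(C)(C)O2)[C@H]1C(O)C(SC)SC
F11 | step 6 | triethylsilyl ether of F10 | O=C1C[C@@H](C)C[C@H](B2OC(C)(C)C(C)(C)O2)[C@H]1C(O[Si](CC)(CC)CC)C(SC)SC
F12 | step 6 | 3-hydroxy-5-methyl-2-{2,2-bis(methylsulfanyl)-1-[(triethylsilyl)oxy]ethyl}cyclohexan-1-one | O=C1C[C@@H](C)C[C@H](O)[C@H]1C(O[Si](CC)(CC)CC)C(SC)SC
F13 | step 6 | 3-[(tert-butyldimethylsilyl)oxy]-5-methyl-2-{2,2-bis(methylsulfanyl)-1-[(triethylsilyl)oxy]ethyl}cyclohexan-1-one | O=C1C[C@@H](C)C[C@H](O[Si](C)(C)C(C)(C)C)[C@H]1C(O[Si](CC)(CC)CC)C(SC)SC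
F14 | step 6 | 3-[(tert-butyldimethylsilyl)oxy]-5-methyl-2-{2,2-bis(methylsulfanyl)-1-[(triethylsilyl)oxy]ethyl}-1-(prop-1-en-2-yl)cyclohexan-1-ol | C=C(C)[C@]1(O)C[C@@H](C)C[C@H](O[Si](C)(C)C(C)(C)C)[C@H]1C(O[Si](CC)(CC)CC)C(SC)SC
F15 | step 15 | (1R,4R,5S,6S,10R)-6-[(tert-butyldimethylsilyl)oxy]-4-[(triethylsilyl)oxy]dauc-8-en-10-ol | O[C@@H]1C=C(C)C[C@H](O[Si](C)(C)C(C)(C)C)[C@@H]2[C@@]1(C)CC[C@@]2(O[Si](CC)(CC)CC)C(C)C
A1 | alternative 1 | 8-methylene hydroazulene-6,10-diol, C4 triethylsilyl ether | O[C@H]1CC(=C)C[C@H](O)[C@@H]2[C@@]1(C)CC[C@@]2(O[Si](CC)(CC)CC)C(C)C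
A2 | alternative 1 | cis-1,2-diformyl-1-methyl-3-isopropyl-3-(triethylsilyloxy)cyclopentane | O=C[C@@H]1[C@](C)(C=O)CC[C@@]1(O[Si](CC)(CC)CC)C(C)C
A3 | alternative 1 | 3-bromo-2-(bromomethyl)prop-1-ene | C=C(CBr)CBr
A4 | alternative 2 | 2-formyl-2-methyl-5-isopropyl-5-(triethylsilyloxy)cyclopentanone | O=C[C@]1(C)CC[C@@](O[Si](CC)(CC)CC)(C(C)C)C1=O
A5 | alternative 2 | 3,4-epoxy-4-methyl-1-isopropyl-1-(triethylsilyloxy)cyclohexan-2-one, epoxide cis to the silyloxy group | C[C@@]12CC[C@@](O[Si](CC)(CC)CC)(C(C)C)C(=O)[C@@H]1O2
A6 | alternative 2 | (S)-terpinen-4-ol | CC1=CC[C@](O)(C(C)C)CC1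
A7 | alternative 3 | isoxazoline-fused hydroazulene, C10 4-methoxybenzyl ether | COc1ccc(CO[C@H]2C=C(C)CC(=NO4)[C@@H]3[C@@]2(C)CC[C@@]34C(C)C)cc1
A8 | alternative 3 | open-chain nitrile oxide with (Z)-alkene tether on the 3-isopropylcyclopent-2-enyl quaternary carbon | COc1ccc(CO[C@@H](/C=C(C)\CC#[N+][O-])[C@]2(C)CCC(C(C)C)=C2)cc1
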